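**Remark on the chemistry:** the target has no stereogenic element (it is achiral), so no stereocontrol is needed. 2-Methylphloroglucinol is taken as commercially available.

**Retrosynthetic overview**
- The diarylmethane is cut between the bridging CH2 (kept on the O-methylated ring B) and the ring carbon of the trihydroxy ring A. Ring B becomes an ortho-quinone methide and ring A a C-nucleophile, as in the presumed biosynthesis of methylene-bridged acylphloroglucinols.
- Enabling feature: the bridging CH2 sits ortho to a free OH of ring B (its other ortho neighbour carries OMe; a further OH is para), so ring B can be unmasked as a quinone methide. Ring A has exactly one unsubstituted ring carbon, flanked by two OH groups.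
- The quinone methide precursor is the benzylic acetate of ring B, made by acetoxymethylation of the 4-O-methyl ether of ring A.
- Both halves come from one acylphloroglucinol, made by Friedel–Crafts propionylation of 2-methylphloroglucinol. No ring is formed in the route; both benzene rings are bought.

Key step: step 4

**Step 1**
Reactants: 1 2-methylbenzene-1,3,5-triol (2-methylphloroglucinol)
Product: 2 1-(2,4,6-trihydroxy-3-methylphenyl)propan-1-one
Conditions: EtCOCl (1.05 equiv), AlCl3 (3.5 equiv), PhNO2/CH2Cl2, 0 °C to 45 °C; then ice/2 M HCl
Reagents that add atoms: propionyl chloride, CCC(=O)Cl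
Why: Friedel–Crafts C-acylation; the two unsubstituted ring carbons of 1 are equivalent by symmetry, so only one mono-ketone can form, and the first acyl group deactivates the ring against a second acylation.

**Step 2**
Reactants: 2 1-(2,4,6-trihydroxy-3-methylphenyl)propan-1-one
Product: 3 1-(2,6-dihydroxy-4-methoxy-3-methylphenyl)propan-1-one
Conditions: Me2SO4 (1.0 equiv), K2CO3 (1.0 equiv), acetone, 0 °C to rt
Reagents that add atoms: dimethyl sulfate, COS(=O)(=O)OC
Why: Williamson-type O-methylation; with one equivalent of base the 4-OH para to the ketone (a vinylogous carboxylic acid, not chelated) should be deprotonated and methylated in preference to the two less acidic ortho OH groups that flank the C=O.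

**Step 3**
Reactants: 3 1-(2,6-dihydroxy-4-methoxy-3-methylphenyl)propan-1-one
Product: 5 (2,4-dihydroxy-6-methoxy-5-methyl-3-propanoylphenyl)methyl acetate, via hydroxymethyl phenol 4 (not isolated)
Conditions: 37% aq. HCHO (3 equiv), NaOAc, AcOH, 80 °C
Reagents that add atoms: formaldehyde, C=O; acetic acid, CC(=O)O
Why: Lederer–Manasse-type ortho-hydroxymethylation at the only unsubstituted ring carbon (ortho to an OH, para to the other), followed by acetolysis of the o-hydroxybenzyl alcohol in buffered AcOH, a known entry to quinone methide precursors of acylresorcinols; excess formaldehyde should hold back self-condensation.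

**Step 4**
Reactants: 5 (2,4-dihydroxy-6-methoxy-5-methyl-3-propanoylphenyl)methyl acetate; 2 1-(2,4,6-trihydroxy-3-methylphenyl)propan-1-one (1.5 equiv)
Product: 7 1-[3-[(2,4-dihydroxy-6-methoxy-5-methyl-3-propanoylphenyl)methyl]-2,4,6-trihydroxy-5-methylphenyl]propan-1-one, via ortho-quinone methide 6 (not isolated)
Conditions: 1,4-dioxane (degassed, 0.05 M), 100 °C, sealed tube, Ar
Reagents that add atoms: none
Why: Thermal 1,4-elimination of acetic acid from 5, through the OH ortho to the CH2OAc group, should give the push-pull stabilised ortho-quinone methide 6 (its para-quinone methide tautomer would lead to the same product). The neutral, enol-like acylphloroglucinol 2 then adds through its single unsubstituted ring carbon to the exocyclic methylene, and tautomerisation restores both aromatic rings. The closest known reaction type is the biomimetic Michael (Friedel–Crafts type) addition of enolic C-nucleophiles to quinone methides released thermally from o-hydroxybenzyl acetates. No ring is closed and no stereocentre is created, so only chemoselectivity is required: cross-coupling over homo-coupling, and C- over O-alkylation. Cross-selectivity is secured because the one-carbon electrophile is installed on ring B alone, 5 has no free ring carbon and 2 has exactly one. The excess of 2 should outrun self-reaction of 6, and the absence of base should suppress retro-Michael scrambling of the methylene bridge.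

**Compound list**
1 | 2-methylbenzene-1,3,5-triol (2-methylphloroglucinol) | Cc1c(O)cc(O)cc1O | starting material
2 | 1-(2,4,6-trihydroxy-3-methylphenyl)propan-1-one | CCC(=O)c1c(O)cc(O)c(C)c1O | intermediate
3 | 1-(2,6-dihydroxy-4-methoxy-3-methylphenyl)propan-1-one | CCC(=O)c1c(O)cc(OC)c(C)c1O | intermediate
4 | 1-[2,6-dihydroxy-3-(hydroxymethyl)-4-methoxy-5-methylphenyl]propan-1-one (not isolated) | CCC(=O)c1c(O)c(CO)c(OC)c(C)c1O | intermediate
5 | (2,4-dihydroxy-6-methoxy-5-methyl-3-propanoylphenyl)methyl acetate | CC(=O)OCc1c(O)c(C(=O)CC)c(O)c(C)c1OC | intermediate
6 | 3-hydroxy-5-methoxy-4-methyl-6-methylidene-2-propanoylcyclohexa-2,4-dien-1-one (ortho-quinone methide, not isolated) | C=C1C(=O)C(C(=O)CC)=C(O)C(C)=C1OC | intermediate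
7 | 1-[3-[(2,4-dihydroxy-6-methoxy-5-methyl-3-propanoylphenyl)methyl]-2,4,6-trihydroxy-5-methylphenyl]propan-1-one | CCC(=O)c1c(O)c(C)c(O)c(Cc2c(O)c(C(=O)CC)c(O)c(C)c2OC)c1O | target

**Step count**
Total steps: 4. Longest linear sequence: 4 steps (1 → 2 → 3 → 5 → 7); compound 2 is used a second time as the nucleophile in step 4.

**Steps most likely to fail, with fallbacks**

Step 4 (key coupling). The quinone methide may be consumed by self-reaction (dimerisation, O-alkylation) before the C–C bond forms, or the methylene bridge may scramble by retro-Michael cleavage of the product. The fallback sets out from 2 and 3 and returns at 7. It is the classical three-component phenolate condensation: equimolar 2 and 3 with aqueous formaldehyde (one equivalent per pair) in dilute aqueous KOH at 0–20 °C, then acidification. Hydroxymethyl phenolates such as 4 should lose hydroxide and be trapped by the other phenolate. The method is statistical by design, so 7 would have to be separated by chromatography or fractional crystallisation from the symmetrical by-products 1,1'-[methylenebis(2,4,6-trihydroxy-5-methyl-3,1-phenylene)]di(propan-1-one) F1 and 1,1'-[methylenebis(2,6-dihydroxy-4-methoxy-5-methyl-3,1-phenylene)]di(propan-1-one) F2.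

Step 2 (mono-O-methylation). Site selectivity may be poor: over-methylation, methylation of an ortho OH, or C-methylation of the phloroglucinol ring. The fallback sets out from 2 and returns at 3. It inverts the logic: exhaustive methylation (excess Me2SO4, K2CO3, acetone, reflux) should give 1-(2,4,6-trimethoxy-3-methylphenyl)propan-1-one F3. Chelation-directed cleavage with excess BCl3 (CH2Cl2, −78 °C to rt) should then remove only the two methyl ethers ortho to the ketone and leave the para OMe untouched.

Step 3 (acetoxymethylation). The quinone methide formed in the flask may be captured by unreacted 3 at its free ring carbon (symmetrical methylene-bis by-product), or a cyclic formal may form with the neighbouring OH. The fallback sets out from 3 and returns at 7. A Mannich reaction (aq. Me2NH, aq. HCHO, EtOH, rt) should give the Mannich base 1-[3-[(dimethylamino)methyl]-2,6-dihydroxy-4-methoxy-5-methylphenyl]propan-1-one F4, which is stable at room temperature. Heating F4 with 2 in dioxane at 100 °C should expel dimethylamine, generate the same quinone methide 6, and give 7 directly.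

**Further compounds**
F1 | step 4 | 1,1'-[methylenebis(2,4,6-trihydroxy-5-methyl-3,1-phenylene)]di(propan-1-one) (symmetrical by-product) | CCC(=O)c1c(O)c(C)c(O)c(Cc2c(O)c(C)c(O)c(C(=O)CC)c2O)c1O
F2 | step 4 | 1,1'-[methylenebis(2,6-dihydroxy-4-methoxy-5-methyl-3,1-phenylene)]di(propan-1-one) (symmetrical by-product) | CCC(=O)c1c(O)c(C)c(OC)c(Cc2c(OC)c(C)c(O)c(C(=O)CC)c2O)c1O
F3 | step 2 | 1-(2,4,6-trimethoxy-3-methylphenyl)propan-1-one | CCC(=O)c1c(OC)cc(OC)c(C)c1OC
F4 | step 3 | 1-[3-[(dimethylamino)methyl]-2,6-dihydroxy-4-methoxy-5-methylphenyl]propan-1-one | CCC(=O)c1c(O)c(CN(C)C)c(OC)c(C)c1O
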